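**One step.** In a one-step world a substance loses the same fraction in each equal time, so its logarithm falls on a straight line and a single time describes it. E looked like that here. Its last reading gave 12.0 min per power of ten in summer and 12.5 min in spring, though spring's cE was twice summer's. I took the mean, 12.3 min, as the tenth-time of E, the time in which E falls by one power of ten, which is first-order decay written in decades.

| setting | summer | spring | violet | teal |
|---|---|---|---|---|
| E | 0.0087 M | 0.019 M | 0.013 M | 0.013 M |
| Q | 2 mol% | 2 mol% | 2 mol% | 2 mol% |
| J | 0.21 mM | 0.21 mM | 0.21 mM | 0.21 mM |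
| remark | run made earlier | run made earlier |  |  |
| time |  |  | 4.0 min | 8.0 min |

- summer (time / min: E / %, X / %, Z / %): 0.200: 97.2, 3.6, 0; 0.333: 94.0, 6.3, 0.4; 0.667: 88.2, 11.3, 0.1; 1.33: 78.8, 20.9, 1.9; 2.50: 61.9, 32.4, 3.8
- spring (time / min: E / %, X / %, Z / %): 0.500: 91.4, 8.8, 1.0; 1.00: 82.9, 15.8, 2.8; 1.33: 77.7, 18.9, 2.8; 2.00: 69.3, 24.0, 6.5; 2.50: 63.2, 27.3, 9.4

(readings scatter by 0.5 percentage points)

- which of these there is most of at the end, counted by the E in it, violet (X / Z / E)
- which of these there is most of at the end, counted by the E in it, teal (X / Z / E)
- final amount of the leader among these, as a percentage of the E charged, in violet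
- final amount of the leader among these, as a percentage of the E charged, in teal

**Which stop.** I had to decide whether to stop at 4.0 min (violet) or leave the flask until 8.0 min (teal), and that hung on whether E still led. E, X and Z share the charge, so once E is under a third, something else holds more. By my tenth-time E reaches a third at 5.86 min, and teal runs longer, with E at 22.3 %. On that estimate the leader in teal holds at least 38.9 %. I chose X as a judgement: at 2.50 min Z held 25.6 % of the converted E in spring, the richer flask, less than X, but that share had risen from 10.2 % at 0.500 min, so this reading gave no bound for teal at 8.0 min.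

Violet gives E 47.2 %. X could pass that only if Z took under 10.5 % of the converted E. Summer already showed 10.5 % at 2.50 min, and violet is richer and runs longer, so I kept E as leader there.

**The check.** The forecast gave E at 47.5 % for violet and X at 40 % for teal, “so X narrowly leads”. Violet held E at 47.5 %, and teal held X at 48.8 %, with E at 22.6 % and Z at 28.6 %.

    E → X (k = 0.00310 s⁻¹)
    Q + X → Q + Z (k = 17.0 M⁻¹ s⁻¹)
    Q + J ⇌ G, settled at all times (K = 2700 M⁻¹)
    Q → L (k = 0.00300 s⁻¹)

**Two clocks.** In violet at 1.64 min, the half-life of E by its step was 3.7 min and that of Q by its step to L was 3.9 min, nearly the same. In teal at 8.00 min, L held 63.3 % of the catalyst charged and free Q 24.7 %. For the flask like violet left until 6.0 min, my tenth-time gives E 32.5 %, and that flask held E at 32.8 % and X at 45.8 %.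

All runs stem from a simulated flask on assumed constants.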